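**Retrosynthetic overview**

1. Locants: ring A is the arene (C4a, C5–C8, C8a; C19 carboxyl on C6, OH on C7 and C8); ring B is C1–C4 (C20 methyl on C1, side chain on C4: C11 carrying C16H2OAc, then C12–C14, then C15 carrying the C17 methyl and C18H2OH).
2. Ring A is bought complete; ring B is closed last, by forming C1–C2 in a copper-hydride-catalysed enantioselective intramolecular hydroalkylation of a C8a vinyl group (C1=C20) with a primary bromide at C2.
3. Enabling feature: C1 is benzylic to ring A, so Cu–H adds across C1=C20 with copper on C1, and C2 ends a three-carbon arm on the ortho carbon C4a, exactly a 6-exo-tet distance away.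
4. The C4/C11 pair comes from an iridium/amine dual-catalytic α-allylation of a side-chain aldehyde (C15 from (R)-3-bromo-2-methylpropan-1-ol) with an aryl vinyl carbinol; the allyl vinyl group becomes C3–C2.
5. 2,3,4-Trihydroxybenzaldehyde maps onto ring A: CHO becomes C4, the 2-OH becomes the C8a handle (triflate, then vinyl), the 3,4-OH pair becomes O8/O7, and C19 enters by iodination/carbonylation.

Key step: step 14

Assumption: the sense of induction of the three chiral catalysts (steps 9 and 14) is taken from their behaviour with simple aryl substrates; if a trial shows the opposite sense, the antipodal ligand is used and nothing else changes.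

**Route**

Step 1
Reactants: 1 2,3,4-trihydroxybenzaldehyde
Product: 2 4-hydroxy-2,2-diphenyl-1,3-benzodioxole-5-carbaldehyde
Conditions: Ph2CCl2, Ph2O, 175 °C
Reagents that add atoms: dichlorodiphenylmethane, ClC(Cl)(c1ccccc1)c1ccccc1
Why: Ketalisation of a catechol with a geminal dichloride; the 2-OH is held in a hydrogen bond to the formyl group, so the dioxole should close across the 3- and 4-oxygens.

Step 2
Reactants: 2 4-hydroxy-2,2-diphenyl-1,3-benzodioxole-5-carbaldehyde
Product: 3 4-hydroxy-7-iodo-2,2-diphenyl-1,3-benzodioxole-5-carbaldehyde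
Conditions: NIS, MeCN, 0 °C to rt
Reagents that add atoms: N-iodosuccinimide, O=C1CCC(=O)N1I
Why: Electrophilic aromatic iodination; the position para to the free phenol (ortho to the dioxole oxygen, meta to the formyl group) is the only activated site.

Step 3
Reactants: 3 4-hydroxy-7-iodo-2,2-diphenyl-1,3-benzodioxole-5-carbaldehyde
Product: 4 benzyl 6-formyl-7-hydroxy-2,2-diphenyl-1,3-benzodioxole-4-carboxylate
Conditions: Pd(OAc)2 (cat.), dppf, CO (1 atm), BnOH, Et3N, DMF, 70 °C
Reagents that add atoms: carbon monoxide, [C-]#[O+]; benzyl alcohol, OCc1ccccc1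
Why: Palladium-catalysed alkoxycarbonylation of an aryl iodide (oxidative addition, CO insertion, alcoholysis) installs the future C19 carboxyl as a benzyl ester that the final hydrogenolysis removes.

Step 4
Reactants: 4 benzyl 6-formyl-7-hydroxy-2,2-diphenyl-1,3-benzodioxole-4-carboxylate
Product: 5 benzyl 6-formyl-2,2-diphenyl-7-(triflyloxy)-1,3-benzodioxole-4-carboxylate
Conditions: Tf2O, pyridine, CH2Cl2, 0 °C
Reagents that add atoms: trifluoromethanesulfonic anhydride, O=S(=O)(OS(=O)(=O)C(F)(F)F)C(F)(F)F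
Why: O-Sulfonylation of the phenol turns the C8a oxygen into a cross-coupling handle.

Step 5
Reactants: 5 benzyl 6-formyl-2,2-diphenyl-7-(triflyloxy)-1,3-benzodioxole-4-carboxylate
Product: 6 racemic aryl vinyl carbinol (1-hydroxyprop-2-en-1-yl in place of the formyl group of 5)
Conditions: vinylmagnesium bromide, THF, −78 °C; then H2O
Reagents that add atoms: vinylmagnesium bromide, C=C[Mg]Br
Why: Grignard 1,2-addition; at −78 °C the aldehyde should react ahead of the benzoate and the triflate, and the carbinol centre may stay racemic because step 9 erases it.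

Step 6
Reactants: 7 (R)-3-bromo-2-methylpropan-1-ol
Product: 8 (R)-[(3-bromo-2-methylpropoxy)methyl]benzene
Conditions: benzyl 2,2,2-trichloroacetimidate, TfOH (cat.), cyclohexane/CH2Cl2, 0 °C to rt
Reagents that add atoms: benzyl 2,2,2-trichloroacetimidate, N=C(OCc1ccccc1)C(Cl)(Cl)Cl
Why: Acid-catalysed O-benzylation with a trichloroacetimidate; no alkoxide forms, so the bromide cannot close to an oxetane and the stereocentre is untouched.

Step 7
Reactants: 8 (R)-[(3-bromo-2-methylpropoxy)methyl]benzene, 9 5-bromopent-1-ene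
Product: 11 (S)-{[(2-methyloct-7-en-1-yl)oxy]methyl}benzene, via Grignard reagent 10 (not isolated)
Conditions: Mg, THF, 40 °C; then 9, Li2CuCl4 (cat.), THF/NMP, 0 °C
Reagents that add atoms: none
Why: Copper-catalysed sp3–sp3 cross-coupling of a primary Grignard reagent with a primary alkyl bromide; the stereocentre is β to the metal and cannot epimerise.

Step 8
Reactants: 11 (S)-{[(2-methyloct-7-en-1-yl)oxy]methyl}benzene
Product: 13 (S)-7-(benzyloxy)-6-methylheptanal, via ozonide 12 (not isolated)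
Conditions: O3, CH2Cl2, −78 °C; then PPh3, −78 °C to rt
Reagents that add atoms: ozone, [O-][O+]=O
Why: Ozonolysis with reductive work-up cleaves the terminal alkene to the aldehyde; the benzyl ether should survive if ozone addition is stopped at the end point.

Step 9
Reactants: 6 racemic aryl vinyl carbinol, 13 (S)-7-(benzyloxy)-6-methylheptanal
Product: 15 C16 alcohol with (4S,11S,15S) configuration (vinyl on C4, triflate on C8a), via aldehyde 14 (not isolated)
Conditions: [Ir(cod)Cl]2 (cat.), (R)-BINOL-derived N-(dibenzo[b,f]azepin-5-yl) phosphoramidite (P,olefin ligand), (R)-2-{bis[3,5-bis(trifluoromethyl)phenyl][(trimethylsilyl)oxy]methyl}pyrrolidine (cat.), dimethyl hydrogen phosphate (cat.), ClCH2CH2Cl, 25 °C; then NaBH4, MeOH, 0 °C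
Reagents that add atoms: none
Why: Stereodivergent dual catalysis (iridium-catalysed allylic substitution merged with enamine catalysis): the iridium complex should ionise either enantiomer of 6 to one π-allyl whose aryl-bearing terminus (C4) is attacked under ligand control by the enamine of 13, the amine antipode fixing C11 independently, and the in-flask borohydride reduction protects the α-stereocentre of 14 from epimerisation.

Step 10
Reactants: 15 C16 alcohol (vinyl on C4, triflate on C8a)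
Product: 16 C16 tert-butyldimethylsilyl ether of 15
Conditions: TBSCl, imidazole, DMF, rt
Reagents that add atoms: tert-butyldimethylsilyl chloride, CC(C)(C)[Si](C)(C)Cl
Why: Silyl ether formation masks C16–OH against the later alkoxide base and keeps it distinct from C18–OBn.

Step 11
Reactants: 16 C16 silyl ether (vinyl on C4, triflate on C8a)
Product: 18 C2 primary alcohol (triflate on C8a), via alkylborane 17 (not isolated)
Conditions: 9-BBN, THF, 0 °C to rt; then NaBO3·4H2O, H2O, rt
Reagents that add atoms: sodium perborate (tetrahydrate), [Na+].[Na+].O[B-]1(O)OO[B-](O)(O)OO1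
Why: Hydroboration–oxidation; 9-BBN places boron on the terminal carbon C2 (anti-Markovnikov), perborate is mild enough for the triflate and the benzyl ester, and running this before the aryl vinyl group exists avoids any alkene/alkene selectivity question.

Step 12
Reactants: 18 C2 primary alcohol (triflate on C8a)
Product: 19 C2 primary alcohol with a vinyl group on C8a
Conditions: vinylboronic acid pinacol ester, Pd(OAc)2 (cat.), SPhos, K3PO4, THF/H2O, 60 °C
Reagents that add atoms: vinylboronic acid pinacol ester, C=CB1OC(C)(C)C(C)(C)O1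
Why: Suzuki–Miyaura coupling; a bulky electron-rich biarylphosphine should let zerovalent palladium insert into the doubly ortho-substituted C8a–OTf bond, and the free alcohol and benzyl ester are inert to phosphate base.

Step 13
Reactants: 19 C2 primary alcohol with a vinyl group on C8a
Product: 20 C2 primary bromide with a vinyl group on C8a (cyclisation precursor)
Conditions: CBr4, PPh3, CH2Cl2, 0 °C
Reagents that add atoms: carbon tetrabromide, BrC(Br)(Br)Br
Why: Appel reaction (SN2 at a primary carbon) under neutral conditions that spare the silyl ether, the ketal and the styrene.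

Step 14
Reactants: 20 C2 primary bromide with a vinyl group on C8a
Product: 22 protected tetralin with (1R,4S,11S,15S) configuration, via benzylic alkylcopper 21 (not isolated)
Conditions: Cu(OAc)2 (cat.), (R)-DTBM-SEGPHOS, (MeO)2MeSiH, LiOt-Bu, THF, 40 °C
Reagents that add atoms: none
Why: Cu(OAc)2, the bisphosphine and the silane should give a ligated copper hydride that adds across the C8a vinyl group in the Markovnikov sense (hydride to C20, copper to benzylic C1, giving 21), and this nucleophile then displaces the primary bromide at C2 so that C1–C2 forms and ring B closes in a 6-exo-tet mode, while LiOt-Bu (chosen so the benzyl ester is not exchanged) and the silane return the copper bromide to the hydride. The closest known reaction type is the copper-hydride-catalysed enantioselective intramolecular hydroalkylation of bromide-tethered vinyl arenes, which gives four- to six-membered and benzo-fused rings. The new stereocentre C1 is set by the ligand in the hydrocupration (catalyst control, (R) expected from the (R)-ligand) and is carried through because the C–C bond forms with retention at the copper-bearing carbon; C4, C11 and C15 are spectators. In the 1,4-trans product both the C20 methyl and the C11 branch can sit pseudoaxial, away from the peri positions, so closure from the catalyst-preferred epimer is unstrained. The step needs Markovnikov regiochemistry (secured by benzylic stabilisation from ring A), hydrocupration faster than direct C–Br reduction (favoured by the bulky electron-rich bisphosphine) and cyclisation over intermolecular alkylation (secured by the ortho placement of the three-carbon arm on C4a); the tied-back dioxole oxygen keeps the vinyl group accessible.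

Step 15
Reactants: 22 protected tetralin (C16–OTBS)
Product: 23 C16 alcohol of the tetralin
Conditions: HF·pyridine, THF/pyridine, 0 °C to rt
Reagents that add atoms: none
Why: Fluoride-mediated cleavage of the Si–O bond; buffered HF·pyridine should leave the ketal, the benzyl ether and the benzyl ester intact.

Step 16
Reactants: 23 C16 alcohol of the tetralin
Product: 24 C16 acetate of the tetralin
Conditions: Ac2O, pyridine, DMAP (cat.), CH2Cl2, rt
Reagents that add atoms: acetic anhydride, CC(=O)OC(C)=O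
Why: DMAP-catalysed acetylation of the only free hydroxyl; the phenols, the acid and C18–OH are all masked, so no selectivity question arises.

Step 17
Reactants: 24 C16 acetate of the tetralin
Product: 25 target acid
Conditions: H2 (1 atm), Pd/C, EtOAc/MeOH, rt
Reagents that add atoms: none
Why: Hydrogenolysis removes the benzyl ether, the benzyl ester and the diphenylmethylene ketal (all benzylic C–O bonds) in one operation, while the acetate, the arene and the four stereocentres are untouched.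

**Compound list**

1 | 2,3,4-trihydroxybenzaldehyde | O=Cc1ccc(O)c(O)c1O | starting material
2 | 4-hydroxy-2,2-diphenyl-1,3-benzodioxole-5-carbaldehyde | O=Cc1ccc2OC(c3ccccc3)(c3ccccc3)Oc2c1O | intermediate
3 | 4-hydroxy-7-iodo-2,2-diphenyl-1,3-benzodioxole-5-carbaldehyde | O=Cc1cc(I)c2OC(c3ccccc3)(c3ccccc3)Oc2c1O | intermediate
4 | benzyl 6-formyl-7-hydroxy-2,2-diphenyl-1,3-benzodioxole-4-carboxylate | O=Cc1cc(C(=O)OCc2ccccc2)c2OC(c3ccccc3)(c3ccccc3)Oc2c1O | intermediate
5 | benzyl 6-formyl-2,2-diphenyl-7-{[(trifluoromethyl)sulfonyl]oxy}-1,3-benzodioxole-4-carboxylate | O=Cc1cc(C(=O)OCc2ccccc2)c2OC(c3ccccc3)(c3ccccc3)Oc2c1OS(=O)(=O)C(F)(F)F | intermediate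
6 | benzyl 6-(1-hydroxyprop-2-en-1-yl)-2,2-diphenyl-7-{[(trifluoromethyl)sulfonyl]oxy}-1,3-benzodioxole-4-carboxylate (racemic) | C=CC(O)c1cc(C(=O)OCc2ccccc2)c2OC(c3ccccc3)(c3ccccc3)Oc2c1OS(=O)(=O)C(F)(F)F | intermediate
7 | (R)-3-bromo-2-methylpropan-1-ol | BrC[C@H](C)CO | starting material
8 | (R)-[(3-bromo-2-methylpropoxy)methyl]benzene | BrC[C@H](C)COCc1ccccc1 | intermediate
9 | 5-bromopent-1-ene | C=CCCCBr | starting material
10 | [(2R)-3-(benzyloxy)-2-methylpropyl]magnesium bromide | Br[Mg]C[C@H](C)COCc1ccccc1 | intermediate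
11 | (S)-{[(2-methyloct-7-en-1-yl)oxy]methyl}benzene | C=CCCCC[C@H](C)COCc1ccccc1 | intermediate
12 | 3-[(5S)-6-(benzyloxy)-5-methylhexyl]-1,2,4-trioxolane | C1(CCCC[C@H](C)COCc2ccccc2)OCOO1 | intermediate
13 | (S)-7-(benzyloxy)-6-methylheptanal | O=CCCCC[C@H](C)COCc1ccccc1 | intermediate
14 | benzyl 6-[(3S,4S,8S)-9-(benzyloxy)-4-formyl-8-methylnon-1-en-3-yl]-2,2-diphenyl-7-{[(trifluoromethyl)sulfonyl]oxy}-1,3-benzodioxole-4-carboxylate | O=C[C@@H](CCC[C@H](C)COCc1ccccc1)[C@H](C=C)c1cc(C(=O)OCc2ccccc2)c2OC(c3ccccc3)(c3ccccc3)Oc2c1OS(=O)(=O)C(F)(F)F | intermediate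
15 | benzyl 6-[(3S,4S,8S)-9-(benzyloxy)-4-(hydroxymethyl)-8-methylnon-1-en-3-yl]-2,2-diphenyl-7-{[(trifluoromethyl)sulfonyl]oxy}-1,3-benzodioxole-4-carboxylate | OC[C@@H](CCC[C@H](C)COCc1ccccc1)[C@H](C=C)c1cc(C(=O)OCc2ccccc2)c2OC(c3ccccc3)(c3ccccc3)Oc2c1OS(=O)(=O)C(F)(F)F | intermediate
16 | benzyl 6-[(3S,4S,8S)-9-(benzyloxy)-4-{[(tert-butyldimethylsilyl)oxy]methyl}-8-methylnon-1-en-3-yl]-2,2-diphenyl-7-{[(trifluoromethyl)sulfonyl]oxy}-1,3-benzodioxole-4-carboxylate | CC(C)(C)[Si](C)(C)OC[C@@H](CCC[C@H](C)COCc1ccccc1)[C@H](C=C)c1cc(C(=O)OCc2ccccc2)c2OC(c3ccccc3)(c3ccccc3)Oc2c1OS(=O)(=O)C(F)(F)F | intermediate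
17 | benzyl 6-[(3S,4S,8S)-9-(benzyloxy)-1-(9-borabicyclo[3.3.1]nonan-9-yl)-4-{[(tert-butyldimethylsilyl)oxy]methyl}-8-methylnonan-3-yl]-2,2-diphenyl-7-{[(trifluoromethyl)sulfonyl]oxy}-1,3-benzodioxole-4-carboxylate | CC(C)(C)[Si](C)(C)OC[C@@H](CCC[C@H](C)COCc1ccccc1)[C@H](CCB4C5CCCC4CCC5)c1cc(C(=O)OCc2ccccc2)c2OC(c3ccccc3)(c3ccccc3)Oc2c1OS(=O)(=O)C(F)(F)F | intermediate
18 | benzyl 6-[(3S,4S,8S)-9-(benzyloxy)-4-{[(tert-butyldimethylsilyl)oxy]methyl}-1-hydroxy-8-methylnonan-3-yl]-2,2-diphenyl-7-{[(trifluoromethyl)sulfonyl]oxy}-1,3-benzodioxole-4-carboxylate | CC(C)(C)[Si](C)(C)OC[C@@H](CCC[C@H](C)COCc1ccccc1)[C@H](CCO)c1cc(C(=O)OCc2ccccc2)c2OC(c3ccccc3)(c3ccccc3)Oc2c1OS(=O)(=O)C(F)(F)F | intermediate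
19 | benzyl 6-[(3S,4S,8S)-9-(benzyloxy)-4-{[(tert-butyldimethylsilyl)oxy]methyl}-1-hydroxy-8-methylnonan-3-yl]-7-ethenyl-2,2-diphenyl-1,3-benzodioxole-4-carboxylate | CC(C)(C)[Si](C)(C)OC[C@@H](CCC[C@H](C)COCc1ccccc1)[C@H](CCO)c1cc(C(=O)OCc2ccccc2)c2OC(c3ccccc3)(c3ccccc3)Oc2c1C=C | intermediate
20 | benzyl 6-[(3S,4S,8S)-9-(benzyloxy)-1-bromo-4-{[(tert-butyldimethylsilyl)oxy]methyl}-8-methylnonan-3-yl]-7-ethenyl-2,2-diphenyl-1,3-benzodioxole-4-carboxylate | CC(C)(C)[Si](C)(C)OC[C@@H](CCC[C@H](C)COCc1ccccc1)[C@H](CCBr)c1cc(C(=O)OCc2ccccc2)c2OC(c3ccccc3)(c3ccccc3)Oc2c1C=C | intermediate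
21 | benzylic alkylcopper from 20 (Cu on C1, H added to C20; bisphosphine on copper not drawn) | CC(C)(C)[Si](C)(C)OC[C@@H](CCC[C@H](C)COCc1ccccc1)[C@H](CCBr)c1cc(C(=O)OCc2ccccc2)c2OC(c3ccccc3)(c3ccccc3)Oc2c1[C@H](C)[Cu] | intermediate
22 | benzyl (6S,9R)-6-[(2S,6S)-7-(benzyloxy)-1-[(tert-butyldimethylsilyl)oxy]-6-methylheptan-2-yl]-9-methyl-2,2-diphenyl-6,7,8,9-tetrahydronaphtho[1,2-d][1,3]dioxole-4-carboxylate | CC(C)(C)[Si](C)(C)OC[C@@H](CCC[C@H](C)COCc1ccccc1)[C@@H]1CC[C@@H](C)c2c1cc(C(=O)OCc1ccccc1)c1OC(c3ccccc3)(c3ccccc3)Oc21 | intermediate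
23 | benzyl (6S,9R)-6-[(2S,6S)-7-(benzyloxy)-1-hydroxy-6-methylheptan-2-yl]-9-methyl-2,2-diphenyl-6,7,8,9-tetrahydronaphtho[1,2-d][1,3]dioxole-4-carboxylate | OC[C@@H](CCC[C@H](C)COCc1ccccc1)[C@@H]1CC[C@@H](C)c2c1cc(C(=O)OCc1ccccc1)c1OC(c3ccccc3)(c3ccccc3)Oc21 | intermediate
24 | benzyl (6S,9R)-6-[(2S,6S)-1-acetoxy-7-(benzyloxy)-6-methylheptan-2-yl]-9-methyl-2,2-diphenyl-6,7,8,9-tetrahydronaphtho[1,2-d][1,3]dioxole-4-carboxylate | CC(=O)OC[C@@H](CCC[C@H](C)COCc1ccccc1)[C@@H]1CC[C@@H](C)c2c1cc(C(=O)OCc1ccccc1)c1OC(c3ccccc3)(c3ccccc3)Oc21 | intermediate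
25 | (5R,8S)-8-[(2S,6S)-1-acetoxy-7-hydroxy-6-methylheptan-2-yl]-3,4-dihydroxy-5-methyl-5,6,7,8-tetrahydronaphthalene-2-carboxylic acid | CC(=O)OC[C@@H](CCC[C@H](C)CO)[C@@H]1CC[C@@H](C)c2c1cc(C(=O)O)c(O)c2O | target

**Step count and risks**

Total: 17 steps. Longest linear sequence: 14 steps (steps 1–5 and 9–17, from 1); the side-chain branch (steps 6–8) joins at step 9.

Most likely to fail, in order:

1. Step 14. Hydrocupration of the doubly ortho-substituted vinyl group may be slow, so that reduction of the C–Br bond, oligomerisation or loss of facial control takes over. The fallback sets out from 18 and rejoins at 22, forming C1–C2 as a double bond by metathesis and setting C1 by hydrogenation. Compound 18 is coupled with isopropenylboronic acid pinacol ester (Pd(OAc)2, SPhos, K3PO4) to the isopropenyl alcohol F1. Dess–Martin oxidation gives the aldehyde F2, and Wittig methylenation (Ph3P=CH2) gives the diene F3. Ring-closing metathesis with the second-generation Grubbs catalyst should close ring B with loss of ethene to the 1,2-dihydronaphthalene F4 (C1=C2, methyl on C1). Hydrogenation of this trisubstituted styrene-type double bond with a chiral iridium phosphinooxazoline complex [Ir(cod)(L*)]BArF under H2 (catalyst-controlled face selection, benzyl groups untouched) should then give 22.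

2. Step 9. Ionisation of the ortho-substituted carbinol may be slow and the two catalytic cycles may fall out of step, leading to self-condensation of the aldehyde or poor diastereocontrol. The fallback sets out from 5 and 13 and rejoins at 15, building the C4–C11 bond by a sigmatropic rearrangement. Pinnick oxidation of 13 gives (S)-7-(benzyloxy)-6-methylheptanoic acid F5. Aldehyde 5 is homologated with (triphenylphosphoranylidene)acetaldehyde to the (E)-enal F6 and reduced under Luche conditions (NaBH4, CeCl3) to the (E)-allylic alcohol F7. Esterification of F5 with F7 (EDC, DMAP) gives the allyl ester F8. An enantioselective Ireland–Claisen rearrangement through a chiral boron enolate (C2-symmetric 2-bromo-1,3-bis(arylsulfonyl)-4,5-diphenyl-1,3,2-diazaborolidine, tertiary amine, −78 °C to rt) should give the pent-4-enoic acid F9 through a chair transition state; the amine/solvent pair is chosen for the enolate geometry that leads to the anti acid and the diamine antipode for the (S,S) series. Activation with isobutyl chloroformate/N-methylmorpholine to the mixed anhydride F10 (not isolated) and NaBH4 reduction should give 15 without touching the vinyl group or the benzyl ester.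

3. Step 12. Oxidative addition and transmetalation at the doubly ortho-substituted triflate may be slow, so that triflate hydrolysis or protodeboronation of the vinyl boronate competes. The fallback sets out from 5 and rejoins at 19, moving the coupling to the activated, less hindered triflate ortho to the formyl group and relying later on chemoselective hydroboration. Suzuki–Miyaura vinylation of 5 gives the vinyl aldehyde F11, and vinylmagnesium bromide gives the racemic divinyl carbinol F12. The dual-catalytic allylation of step 9 with 13 gives the aldehyde F13 (not isolated), which NaBH4 reduces to the alcohol F14; silylation gives the silyl ether F15. 9-BBN should then add to the alkyl-substituted vinyl group far faster than to the conjugated, doubly ortho-substituted aryl vinyl group, giving the alkylborane F16 (not isolated), and perborate oxidation gives 19.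

**Further compounds**

F1 | step 14 | benzyl 6-[(3S,4S,8S)-9-(benzyloxy)-4-{[(tert-butyldimethylsilyl)oxy]methyl}-1-hydroxy-8-methylnonan-3-yl]-2,2-diphenyl-7-(prop-1-en-2-yl)-1,3-benzodioxole-4-carboxylate | CC(C)(C)[Si](C)(C)OC[C@@H](CCC[C@H](C)COCc1ccccc1)[C@H](CCO)c1cc(C(=O)OCc2ccccc2)c2OC(c3ccccc3)(c3ccccc3)Oc2c1C(C)=C
F2 | step 14 | benzyl 6-[(3S,4S,8S)-9-(benzyloxy)-4-{[(tert-butyldimethylsilyl)oxy]methyl}-8-methyl-1-oxononan-3-yl]-2,2-diphenyl-7-(prop-1-en-2-yl)-1,3-benzodioxole-4-carboxylate | CC(C)(C)[Si](C)(C)OC[C@@H](CCC[C@H](C)COCc1ccccc1)[C@H](CC=O)c1cc(C(=O)OCc2ccccc2)c2OC(c3ccccc3)(c3ccccc3)Oc2c1C(C)=C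
F3 | step 14 | benzyl 6-[(4S,5S,9S)-10-(benzyloxy)-5-{[(tert-butyldimethylsilyl)oxy]methyl}-9-methyldec-1-en-4-yl]-2,2-diphenyl-7-(prop-1-en-2-yl)-1,3-benzodioxole-4-carboxylate | CC(C)(C)[Si](C)(C)OC[C@@H](CCC[C@H](C)COCc1ccccc1)[C@H](CC=C)c1cc(C(=O)OCc2ccccc2)c2OC(c3ccccc3)(c3ccccc3)Oc2c1C(C)=C
F4 | step 14 | benzyl (6S)-6-[(2S,6S)-7-(benzyloxy)-1-[(tert-butyldimethylsilyl)oxy]-6-methylheptan-2-yl]-9-methyl-2,2-diphenyl-6,7-dihydronaphtho[1,2-d][1,3]dioxole-4-carboxylate | CC(C)(C)[Si](C)(C)OC[C@@H](CCC[C@H](C)COCc1ccccc1)[C@@H]1CC=C(C)c2c1cc(C(=O)OCc1ccccc1)c1OC(c3ccccc3)(c3ccccc3)Oc21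
F5 | step 9 | (S)-7-(benzyloxy)-6-methylheptanoic acid | OC(=O)CCCC[C@H](C)COCc1ccccc1
F6 | step 9 | benzyl 6-[(E)-3-oxoprop-1-en-1-yl]-2,2-diphenyl-7-{[(trifluoromethyl)sulfonyl]oxy}-1,3-benzodioxole-4-carboxylate | O=C/C=C/c1cc(C(=O)OCc2ccccc2)c2OC(c3ccccc3)(c3ccccc3)Oc2c1OS(=O)(=O)C(F)(F)F
F7 | step 9 | benzyl 6-[(E)-3-hydroxyprop-1-en-1-yl]-2,2-diphenyl-7-{[(trifluoromethyl)sulfonyl]oxy}-1,3-benzodioxole-4-carboxylate | OC/C=C/c1cc(C(=O)OCc2ccccc2)c2OC(c3ccccc3)(c3ccccc3)Oc2c1OS(=O)(=O)C(F)(F)F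
F8 | step 9 | (E)-allyl ester of F5 with F7 | O=C(CCCC[C@H](C)COCc1ccccc1)OC/C=C/c1cc(C(=O)OCc2ccccc2)c2OC(c3ccccc3)(c3ccccc3)Oc2c1OS(=O)(=O)C(F)(F)F
F9 | step 9 | (2S,3S)-2-[(4S)-5-(benzyloxy)-4-methylpentyl]-3-aryl-pent-4-enoic acid (aryl = the benzodioxole of 5 attached at its position 6) | OC(=O)[C@@H](CCC[C@H](C)COCc1ccccc1)[C@H](C=C)c1cc(C(=O)OCc2ccccc2)c2OC(c3ccccc3)(c3ccccc3)Oc2c1OS(=O)(=O)C(F)(F)F
F10 | step 9 | mixed isobutyl carbonic anhydride of F9 | CC(C)COC(=O)OC(=O)[C@@H](CCC[C@H](C)COCc1ccccc1)[C@H](C=C)c1cc(C(=O)OCc2ccccc2)c2OC(c3ccccc3)(c3ccccc3)Oc2c1OS(=O)(=O)C(F)(F)F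
F11 | step 12 | benzyl 7-ethenyl-6-formyl-2,2-diphenyl-1,3-benzodioxole-4-carboxylate | O=Cc1cc(C(=O)OCc2ccccc2)c2OC(c3ccccc3)(c3ccccc3)Oc2c1C=C
F12 | step 12 | benzyl 7-ethenyl-6-(1-hydroxyprop-2-en-1-yl)-2,2-diphenyl-1,3-benzodioxole-4-carboxylate (racemic) | C=CC(O)c1cc(C(=O)OCc2ccccc2)c2OC(c3ccccc3)(c3ccccc3)Oc2c1C=C
F13 | step 12 | benzyl 6-[(3S,4S,8S)-9-(benzyloxy)-4-formyl-8-methylnon-1-en-3-yl]-7-ethenyl-2,2-diphenyl-1,3-benzodioxole-4-carboxylate | O=C[C@@H](CCC[C@H](C)COCc1ccccc1)[C@H](C=C)c1cc(C(=O)OCc2ccccc2)c2OC(c3ccccc3)(c3ccccc3)Oc2c1C=C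
F14 | step 12 | benzyl 6-[(3S,4S,8S)-9-(benzyloxy)-4-(hydroxymethyl)-8-methylnon-1-en-3-yl]-7-ethenyl-2,2-diphenyl-1,3-benzodioxole-4-carboxylate | OC[C@@H](CCC[C@H](C)COCc1ccccc1)[C@H](C=C)c1cc(C(=O)OCc2ccccc2)c2OC(c3ccccc3)(c3ccccc3)Oc2c1C=C
F15 | step 12 | benzyl 6-[(3S,4S,8S)-9-(benzyloxy)-4-{[(tert-butyldimethylsilyl)oxy]methyl}-8-methylnon-1-en-3-yl]-7-ethenyl-2,2-diphenyl-1,3-benzodioxole-4-carboxylate | CC(C)(C)[Si](C)(C)OC[C@@H](CCC[C@H](C)COCc1ccccc1)[C@H](C=C)c1cc(C(=O)OCc2ccccc2)c2OC(c3ccccc3)(c3ccccc3)Oc2c1C=C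
F16 | step 12 | benzyl 6-[(3S,4S,8S)-9-(benzyloxy)-1-(9-borabicyclo[3.3.1]nonan-9-yl)-4-{[(tert-butyldimethylsilyl)oxy]methyl}-8-methylnonan-3-yl]-7-ethenyl-2,2-diphenyl-1,3-benzodioxole-4-carboxylate | CC(C)(C)[Si](C)(C)OC[C@@H](CCC[C@H](C)COCc1ccccc1)[C@H](CCB4C5CCCC4CCC5)c1cc(C(=O)OCc2ccccc2)c2OC(c3ccccc3)(c3ccccc3)Oc2c1C=C
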